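**Plan**

1. Numbering: ring A = C1 (bears C1', the alkene carbon with the oxo-chain), C2 (CH–OAc), O3, C4 (=CH–O), C5, C10. Ring B = C5, C6 (bears C11H2–C12H=C13(CH3)–C14H2OAc), O7, C8 (C=O), C9 (CH2), C10. Enabling feature: C9 lies between the O7–C8 ester and C10, and C5 carries C4. A diazoacetate on O7 can therefore add C9 across a C5=C10 alkene, and the extra C5–C9 bond, flanked by the C8 carbonyl and a C4 formyl group, is easy to cut afterwards.
2. Retrosynthetic cuts, in order: C2–OAc and O3–C2 (ring A opens to a C4 enolate and a C2 aldehyde); C5–C9 re-joined (ring B contracts to a cyclopropane-fused γ-lactone); C9–C10 and C5–C9 (carbene addition from O7); C6–C11 (vinylogous aldol); C5=C10 (Z-olefination); C1–C2 (auxiliary alkylation); C1'–chain (diketene plus Grignard reagent).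
3. Forward: the open chain C1'–C1–C10=C5–C6–C11…C14 is built first. The γ-lactone and cyclopropane then close together. Ring B arises by reductive cleavage of C5–C9. Ring A closes last, when the C4 enolate oxygen adds to the C2 aldehyde and the lactol is acetylated in the same flask.
4. Stereochemistry: C1 from (S)-4-benzyl-2-oxazolidinone; C6 from a reagent-controlled vinylogous Mukaiyama aldol; C10 from the Z-alkene and C6 (allylic 1,3-strain) in the carbene addition, reinforced by the chiral rhodium catalyst; C2 by kinetic acetylation trans to C1'; the C12=C13 E-alkene from the tiglate dienolate.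
5. Masking: the ketone travels as a terminal alkene (Wacker oxidation after the key step). C2 and C4 travel as TIPS-oxymethyl groups and are oxidised together near the end. No free C2 aldehyde is present until ring A is ready to close, because a free 1,5-dialdehyde would enolise towards C1 and give the wrong enol ether.

Key step: step 15

Remark on the chemistry: the face selectivities assigned to the oxazaborolidinone (step 11) and to the rhodium catalyst enantiomer (step 15) follow the accepted models for these reagents and would be checked on 23 and 28; if the sense is opposite, the antipodal reagent is used.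

Step 1
Reactants: 1 5-bromopent-1-ene; 2 diketene
Product: 4 3-methylideneoct-7-enoic acid, via pent-4-enylmagnesium bromide 3 (not isolated)
Conditions: Mg, THF, rt; then 2, NiCl2 (5 mol%), THF, −30 °C to rt; aq. HCl
Reagents that add atoms: none
Why: Nickel-catalysed cross-coupling of a Grignard reagent with diketene replaces the vinylic C–O bond by the alkyl group and opens the ring to the magnesium carboxylate, giving the 3-methylidene acid (C10, C1, C1' and the chain) in one operation with no stereocentre.

Step 2
Reactants: 4 3-methylideneoct-7-enoic acid; 5 (S)-4-benzyl-1,3-oxazolidin-2-one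
Product: 7 (4S)-4-benzyl-3-(3-methylideneoct-7-enoyl)-1,3-oxazolidin-2-one, via mixed pivalic anhydride 6 (not isolated)
Conditions: t-BuCOCl, Et3N, THF, −20 °C; then 5, LiCl, rt
Reagents that add atoms: none
Why: Mixed-anhydride N-acylation of the oxazolidinone with LiCl/Et3N activation is mild enough to keep the alkene out of conjugation.

Step 3
Reactants: 7 N-acyl oxazolidinone; 8 (triisopropylsiloxy)methyl chloride
Product: 10 (4S)-4-benzyl-3-[(2R)-3-methylidene-2-{[(triisopropylsilyl)oxy]methyl}oct-7-enoyl]-1,3-oxazolidin-2-one, via trichlorotitanium enolate 9 (not isolated)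
Conditions: TiCl4, i-Pr2NEt, CH2Cl2, 0 °C; then 8, 0 °C
Reagents that add atoms: none
Why: Evans-type alkylation of a chelated chlorotitanium Z-enolate with a chloromethyl ether: the silyloxymethyl electrophile enters on the face away from the benzyl group, which sets C1 and attaches C2 at the alcohol oxidation level.

Step 4
Reactants: 10 alkylated imide
Product: 11 (2S)-3-methylidene-2-{[(triisopropylsilyl)oxy]methyl}oct-7-en-1-ol
Conditions: LiBH4, THF, 0 °C to rt
Reagents that add atoms: none
Why: Hydride cleavage of the N-acyl oxazolidinone frees C10 as a primary alcohol and returns the auxiliary, and the bulky TIPS ether resists the 1,3-silyl shift that would racemise C1.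

Step 5
Reactants: 11 primary alcohol
Product: 12 (2R)-3-methylidene-2-{[(triisopropylsilyl)oxy]methyl}oct-7-enal
Conditions: Dess–Martin periodinane, NaHCO3, CH2Cl2, 0 °C; used crude
Reagents that add atoms: none
Why: Dess–Martin oxidation under bicarbonate buffer gives the α-branched β,γ-unsaturated aldehyde without amine base, and immediate use keeps C1 from enolising.

Step 6
Reactants: 13 methyl 2-[bis(2,2,2-trifluoroethoxy)phosphoryl]acetate; 8 (triisopropylsiloxy)methyl chloride
Product: 15 methyl 2-[bis(2,2,2-trifluoroethoxy)phosphoryl]-3-[(triisopropylsilyl)oxy]propanoate (racemic), via sodium phosphonate salt 14 (not isolated)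
Conditions: NaH, THF, 0 °C; then 8, 0 °C to rt
Reagents that add atoms: none
Why: C-Alkylation of the stabilised phosphonoacetate carbanion with a reactive α-chloro ether, as in malonate alkylation, puts the future C4 oxygen on the olefination reagent.

Step 7
Reactants: 12 aldehyde; 15 phosphonate
Product: 17 methyl (2Z,4R)-5-methylidene-2,4-bis{[(triisopropylsilyl)oxy]methyl}deca-2,9-dienoate, via potassium phosphonate salt 16 (not isolated)
Conditions: KN(SiMe3)2, 18-crown-6, THF, −78 °C; then 12, −78 °C
Reagents that add atoms: none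
Why: Still–Gennari olefination: with the electron-poor trifluoroethyl phosphonate, elimination from the first-formed adduct is fast and kinetically controlled, so the ester carbon (C6) ends cis to C1 on the new C5=C10 alkene.

Step 8
Reactants: 17 Z-enoate
Product: 18 (2E,4R)-5-methylidene-2,4-bis{[(triisopropylsilyl)oxy]methyl}deca-2,9-dien-1-ol
Conditions: i-Bu2AlH, CH2Cl2, −78 °C; aq. potassium sodium tartrate
Reagents that add atoms: none
Why: 1,2-Reduction of the enoate by i-Bu2AlH at low temperature gives the allylic alcohol and leaves the alkenes and silyl ethers untouched.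

Step 9
Reactants: 18 allylic alcohol
Product: 19 (2Z,4R)-5-methylidene-2,4-bis{[(triisopropylsilyl)oxy]methyl}deca-2,9-dienal
Conditions: MnO2, CH2Cl2, rt
Reagents that add atoms: none
Why: Allylic oxidation with MnO2 is neutral and heterogeneous, which should preserve the Z-geometry of the α-substituted enal.

Step 10
Reactants: 20 methyl (E)-2-methylbut-2-enoate (methyl tiglate)
Product: 22 tert-butyl[(1-methoxy-2-methylbuta-1,3-dien-1-yl)oxy]dimethylsilane, via lithium dienolate 21 (not isolated)
Conditions: LiN(i-Pr)2, DMPU, THF, −78 °C; then t-BuMe2SiCl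
Reagents that add atoms: tert-butyldimethylsilyl chloride, CC(C)(C)[Si](C)(C)Cl
Why: γ-Deprotonation of the tiglate and O-silylation of the dienolate gives the vinylketene silyl acetal needed for the vinylogous aldol reaction.

Step 11
Reactants: 19 Z-enal; 22 silyl dienol ether
Product: 23 methyl (2E,5S,6Z,8R)-5-hydroxy-2-methyl-9-methylidene-6,8-bis{[(triisopropylsilyl)oxy]methyl}tetradeca-2,6,13-trienoate
Conditions: (4R)-4-(1H-indol-3-ylmethyl)-2-phenyl-3-tosyl-1,3,2-oxazaborolidin-5-one (1 equiv, made from N-tosyl-D-tryptophan and PhBCl2), i-PrOH, n-PrCN, −78 °C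
Reagents that add atoms: none
Why: Vinylogous Mukaiyama aldol reaction: the boron Lewis acid activates the formyl group, the dienol ether attacks through its γ-carbon (C11) and returns the E-configured 2-methyl enoate, and the D-tryptophan-derived ring (formyl C–H···O binding plus indole shielding) is expected to leave the Si face of C6 open, giving 5S.

Step 12
Reactants: 23 hydroxy enoate
Product: 24 (2E,5S,6Z,8R)-2-methyl-9-methylidene-6,8-bis{[(triisopropylsilyl)oxy]methyl}tetradeca-2,6,13-triene-1,5-diol
Conditions: i-Bu2AlH, CH2Cl2, −78 °C; aq. potassium sodium tartrate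
Reagents that add atoms: none
Why: i-Bu2AlH reduces the conjugated ester to the primary allylic alcohol (C14) while the secondary C6 alcohol is held as its aluminate.

Step 13
Reactants: 24 diol
Product: 25 (2E,5S,6Z,8R)-5-hydroxy-2-methyl-9-methylidene-6,8-bis{[(triisopropylsilyl)oxy]methyl}tetradeca-2,6,13-trien-1-yl acetate
Conditions: AcCl, 2,4,6-collidine, CH2Cl2, −78 °C
Reagents that add atoms: acetyl chloride, CC(Cl)=O
Why: Kinetic acylation with AcCl/collidine at low temperature selects the unhindered primary allylic hydroxyl over the secondary C6 hydroxyl, which is flanked by the fully substituted C5.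

Step 14
Reactants: 25 monoacetate
Product: 27 (2E,5S,6Z,8R)-5-[(diazoacetyl)oxy]-2-methyl-9-methylidene-6,8-bis{[(triisopropylsilyl)oxy]methyl}tetradeca-2,6,13-trien-1-yl acetate, via glyoxylate tosylhydrazone ester 26 (not isolated)
Conditions: TsNHN=CHCOCl, PhNMe2, CH2Cl2, 0 °C; then Et3N, 0 °C to rt
Reagents that add atoms: glyoxylic acid chloride p-toluenesulfonylhydrazone, Cc1ccc(cc1)S(=O)(=O)NN=CC(Cl)=O
Why: Corey–Myers diazoacetylation: the C6 alcohol is acylated by the glyoxylyl chloride tosylhydrazone and Et3N then expels sulfinate (Bamford–Stevens-type elimination) to give the diazoacetate under conditions the acetate tolerates.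

Step 15
Reactants: 27 allylic diazoacetate
Product: 28 (2E)-2-methyl-4-[(1S,4S,5R,6R)-6-[(2R)-3-methylidene-1-{[(triisopropylsilyl)oxy]}oct-7-en-2-yl]-2-oxo-5-{[(triisopropylsilyl)oxy]methyl}-3-oxabicyclo[3.1.0]hexan-4-yl]but-2-en-1-yl acetate (C1 group endo on the cyclopropane, C11 anti to it)
Conditions: Rh2[(5R)-MEPY]4 (1 mol%; MEPY = methyl 2-oxopyrrolidine-5-carboxylate), CH2Cl2, reflux, 27 added over 10 h by syringe pump
Reagents that add atoms: none
Why: The catalyst decomposes the diazoacetate to a rhodium carbene that adds to the tethered C5=C10 alkene in one concerted, asynchronous step, forming C9–C10 and the temporary C5–C9 bond; the closest known reaction type is the dirhodium carboxamidate-catalysed intramolecular cyclopropanation of allylic diazoacetates to 3-oxabicyclo[3.1.0]hexan-2-ones. The γ-lactone closes through C9–C5 in a 5-exo sense (C10 stays outside the five-membered ring) and the cyclopropane closes by [2+1] addition in the same event. C5 and C9 are set together as the necessarily cis ring fusion, and C10 follows from stereospecific syn addition to the Z-alkene, which places the C1 group endo. The absolute sense of all three comes from C6: allylic 1,3-strain with the cis C1 group makes the C6–H bond eclipse the alkene, so the carbene arrives on the O7 face with C11 anti, and the (5R)-ligand set is the one whose intrinsic preference with achiral allylic diazoacetates matches this face. The step needs chemoselectivity for C5=C10 over the C12=C13, C1'=CH2 and terminal alkenes and over insertion into the allylic C11–H bonds; the carboxamidate catalyst favours five-ring allylic cyclopropanation, the C14 acetate lowers the nucleophilicity of C12=C13, the other alkenes would need medium or large rings, and slow addition suppresses carbene dimerisation.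

Step 16
Reactants: 28 cyclopropane lactone
Product: 29 (2E)-2-methyl-4-[(1S,4S,5R,6R)-6-[(2R)-3-methylidene-7-oxo-1-{[(triisopropylsilyl)oxy]}octan-2-yl]-2-oxo-5-{[(triisopropylsilyl)oxy]methyl}-3-oxabicyclo[3.1.0]hexan-4-yl]but-2-en-1-yl acetate
Conditions: PdCl2 (10 mol%), CuCl, O2 (1 atm), DMF/H2O 7:1, rt
Reagents that add atoms: water, O
Why: Tsuji–Wacker oxidation: Markovnikov hydroxypalladation and β-hydride elimination convert the only monosubstituted alkene into the methyl ketone, the 1,1-disubstituted and trisubstituted alkenes being far less reactive.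

Step 17
Reactants: 29 bis-silyl ether
Product: 30 (2E)-4-[(1S,4S,5R,6R)-6-[(2R)-1-hydroxy-3-methylidene-7-oxooctan-2-yl]-5-(hydroxymethyl)-2-oxo-3-oxabicyclo[3.1.0]hexan-4-yl]-2-methylbut-2-en-1-yl acetate
Conditions: HF·pyridine, pyridine, THF, 0 °C to rt
Reagents that add atoms: none
Why: Fluoride cleavage of both primary TIPS ethers with buffered HF·pyridine is acidic rather than basic, so the new C2 hydroxyl does not transesterify the nearby lactone.

Step 18
Reactants: 30 diol
Product: 31 (2E)-4-[(1S,4S,5S,6R)-5-formyl-6-[(2R)-3-methylidene-1,7-dioxooctan-2-yl]-2-oxo-3-oxabicyclo[3.1.0]hexan-4-yl]-2-methylbut-2-en-1-yl acetate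
Conditions: Dess–Martin periodinane, NaHCO3, CH2Cl2, 0 °C; used crude
Reagents that add atoms: none
Why: Double Dess–Martin oxidation of the two primary alcohols gives a dialdehyde in which the C4 formyl group has no α-hydrogen and the two formyl groups sit trans on the cyclopropane, so no cyclic hemiacetal can form before the ring is opened.

Step 19
Reactants: 31 dialdehyde
Product: 34 target CNP0120157.1 (C1 R; C2 R; C6 S; C10 S), via samarium enolate 32 (not isolated), via samarium lactol alkoxide 33 (not isolated)
Conditions: SmI2 (2.2 equiv), t-BuOH (1.1 equiv), THF, −78 to −40 °C; then Ac2O, −78 to 0 °C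
Reagents that add atoms: acetic anhydride, CC(=O)OC(C)=O
Why: Proposed new method: electron transfer to the C4 formyl group gives a ketyl whose cyclopropylcarbinyl ring opens at C5–C9 (the bond that leaves an ester-stabilised C9 radical), a second SmI2 reduces that radical to the lactone enolate, which t-BuOH protonates, and the remaining trivalent samarium C4 enolate (oxygen syn to C10 because the ketyl oxygen turns away from C6 and C11) adds through oxygen to the C2 formyl group, C-attack being impossible as it would need a four-membered ring; Ac2O then acylates the lactol alkoxide, the less hindered anomer trans to C1' reacting faster while the anomers interconvert; the closest known reactions are the SmI2 opening of cyclopropyl ketones with electrophilic trapping of the samarium enolate and the in-flask O-acetylation of samarium alkoxides; keeping C4=C5 as an enolate throughout avoids the isomeric enol ether towards C1 and base-induced loss of the C6 carboxylate.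

**Compound list**

1 | 5-bromopent-1-ene | C=CCCCBr | starting material
2 | diketene (4-methylideneoxetan-2-one) | C=C1CC(=O)O1 | starting material
3 | pent-4-enylmagnesium bromide | C=CCCC[Mg]Br | intermediate (not isolated)
4 | 3-methylideneoct-7-enoic acid | C=CCCCC(=C)CC(=O)O | intermediate
5 | (S)-4-benzyl-1,3-oxazolidin-2-one | O=C1N[C@@H](Cc2ccccc2)CO1 | starting material
6 | 3-methylideneoct-7-enoic 2,2-dimethylpropanoic anhydride | C=CCCCC(=C)CC(=O)OC(=O)C(C)(C)C | intermediate (not isolated)
7 | (4S)-4-benzyl-3-(3-methylideneoct-7-enoyl)-1,3-oxazolidin-2-one | C=CCCCC(=C)CC(=O)N1C(=O)OC[C@@H]1Cc1ccccc1 | intermediate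
8 | (triisopropylsiloxy)methyl chloride | ClCO[Si](C(C)C)(C(C)C)C(C)C | starting material
9 | trichlorotitanium (Z)-enolate of 7 | C=CCCCC(=C)/C=C(\O[Ti](Cl)(Cl)Cl)N1C(=O)OC[C@@H]1Cc1ccccc1 | intermediate (not isolated)
10 | (4S)-4-benzyl-3-[(2R)-3-methylidene-2-{[(triisopropylsilyl)oxy]methyl}oct-7-enoyl]-1,3-oxazolidin-2-one | O=C1OC[C@H](Cc2ccccc2)N1C(=O)[C@@H](CO[Si](C(C)C)(C(C)C)C(C)C)C(=C)CCCC=C | intermediate
11 | (2S)-3-methylidene-2-{[(triisopropylsilyl)oxy]methyl}oct-7-en-1-ol | OC[C@@H](CO[Si](C(C)C)(C(C)C)C(C)C)C(=C)CCCC=C | intermediate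
12 | (2R)-3-methylidene-2-{[(triisopropylsilyl)oxy]methyl}oct-7-enal | O=C[C@@H](CO[Si](C(C)C)(C(C)C)C(C)C)C(=C)CCCC=C | intermediate
13 | methyl 2-[bis(2,2,2-trifluoroethoxy)phosphoryl]acetate | COC(=O)CP(=O)(OCC(F)(F)F)OCC(F)(F)F | starting material
14 | sodium salt of 13 (phosphonate carbanion) | COC(=O)[CH-]P(=O)(OCC(F)(F)F)OCC(F)(F)F.[Na+] | intermediate (not isolated)
15 | methyl 2-[bis(2,2,2-trifluoroethoxy)phosphoryl]-3-[(triisopropylsilyl)oxy]propanoate (racemic) | COC(=O)C(CO[Si](C(C)C)(C(C)C)C(C)C)P(=O)(OCC(F)(F)F)OCC(F)(F)F | intermediate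
16 | potassium salt of 15 (phosphonate carbanion) | COC(=O)[C-](CO[Si](C(C)C)(C(C)C)C(C)C)P(=O)(OCC(F)(F)F)OCC(F)(F)F.[K+] | intermediate (not isolated)
17 | methyl (2Z,4R)-5-methylidene-2,4-bis{[(triisopropylsilyl)oxy]methyl}deca-2,9-dienoate | COC(=O)/C(CO[Si](C(C)C)(C(C)C)C(C)C)=C\[C@@H](CO[Si](C(C)C)(C(C)C)C(C)C)C(=C)CCCC=C | intermediate
18 | (2E,4R)-5-methylidene-2,4-bis{[(triisopropylsilyl)oxy]methyl}deca-2,9-dien-1-ol | OC/C(CO[Si](C(C)C)(C(C)C)C(C)C)=C\[C@@H](CO[Si](C(C)C)(C(C)C)C(C)C)C(=C)CCCC=C | intermediate
19 | (2Z,4R)-5-methylidene-2,4-bis{[(triisopropylsilyl)oxy]methyl}deca-2,9-dienal | O=C/C(CO[Si](C(C)C)(C(C)C)C(C)C)=C\[C@@H](CO[Si](C(C)C)(C(C)C)C(C)C)C(=C)CCCC=C | intermediate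
20 | methyl (E)-2-methylbut-2-enoate (methyl tiglate) | C/C=C(\C)C(=O)OC | starting material
21 | lithium dienolate of 20 | C=CC(C)=C(OC)[O-].[Li+] | intermediate (not isolated)
22 | tert-butyl[(1-methoxy-2-methylbuta-1,3-dien-1-yl)oxy]dimethylsilane (ketene acetal geometry as formed) | C=CC(C)=C(OC)O[Si](C)(C)C(C)(C)C | intermediate
23 | methyl (2E,5S,6Z,8R)-5-hydroxy-2-methyl-9-methylidene-6,8-bis{[(triisopropylsilyl)oxy]methyl}tetradeca-2,6,13-trienoate | COC(=O)/C(C)=C/C[C@H](O)/C(CO[Si](C(C)C)(C(C)C)C(C)C)=C\[C@@H](CO[Si](C(C)C)(C(C)C)C(C)C)C(=C)CCCC=C | intermediate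
24 | (2E,5S,6Z,8R)-2-methyl-9-methylidene-6,8-bis{[(triisopropylsilyl)oxy]methyl}tetradeca-2,6,13-triene-1,5-diol | OC/C(C)=C/C[C@H](O)/C(CO[Si](C(C)C)(C(C)C)C(C)C)=C\[C@@H](CO[Si](C(C)C)(C(C)C)C(C)C)C(=C)CCCC=C | intermediate
25 | (2E,5S,6Z,8R)-5-hydroxy-2-methyl-9-methylidene-6,8-bis{[(triisopropylsilyl)oxy]methyl}tetradeca-2,6,13-trien-1-yl acetate | CC(=O)OC/C(C)=C/C[C@H](O)/C(CO[Si](C(C)C)(C(C)C)C(C)C)=C\[C@@H](CO[Si](C(C)C)(C(C)C)C(C)C)C(=C)CCCC=C | intermediate
26 | C6 O-[2-(p-toluenesulfonylhydrazono)acetyl] ester of 25 | Cc1ccc(cc1)S(=O)(=O)NN=CC(=O)O[C@@H](C/C=C(\C)COC(C)=O)/C(CO[Si](C(C)C)(C(C)C)C(C)C)=C\[C@@H](CO[Si](C(C)C)(C(C)C)C(C)C)C(=C)CCCC=C | intermediate (not isolated)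
27 | key-step precursor: (2E,5S,6Z,8R)-5-[(diazoacetyl)oxy]-2-methyl-9-methylidene-6,8-bis{[(triisopropylsilyl)oxy]methyl}tetradeca-2,6,13-trien-1-yl acetate | [N-]=[N+]=CC(=O)O[C@@H](C/C=C(\C)COC(C)=O)/C(CO[Si](C(C)C)(C(C)C)C(C)C)=C\[C@@H](CO[Si](C(C)C)(C(C)C)C(C)C)C(=C)CCCC=C | intermediate
28 | key-step product: (1S,4S,5R,6R)-3-oxabicyclo[3.1.0]hexan-2-one with 4-[(E)-4-acetoxy-3-methylbut-2-enyl], 5-(TIPS-oxymethyl) and endo 6-[(2R)-3-methylidene-1-(TIPS-oxy)oct-7-en-2-yl] groups | O=C1O[C@@H](C/C=C(\C)COC(C)=O)[C@@]2(CO[Si](C(C)C)(C(C)C)C(C)C)[C@@H]1[C@H]2[C@@H](CO[Si](C(C)C)(C(C)C)C(C)C)C(=C)CCCC=C | intermediate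
29 | methyl ketone of 28 (side chain now 3-methylidene-7-oxooctan-2-yl) | O=C1O[C@@H](C/C=C(\C)COC(C)=O)[C@@]2(CO[Si](C(C)C)(C(C)C)C(C)C)[C@@H]1[C@H]2[C@@H](CO[Si](C(C)C)(C(C)C)C(C)C)C(=C)CCCC(C)=O | intermediate
30 | keto diol (C4 and C2 hydroxymethyl groups free) | O=C1O[C@@H](C/C=C(\C)COC(C)=O)[C@@]2(CO)[C@@H]1[C@H]2[C@@H](CO)C(=C)CCCC(C)=O | intermediate
31 | keto dialdehyde (C4 formyl on the cyclopropane, C2 formyl on C1) | O=C1O[C@@H](C/C=C(\C)COC(C)=O)[C@@]2(C=O)[C@@H]1[C@H]2[C@@H](C=O)C(=C)CCCC(C)=O | intermediate
32 | diiodosamarium (E)-enolate at C4 of the ring-B δ-lactone, C2 formyl free | I[Sm](I)O/C=C1/[C@H](C/C=C(\C)COC(C)=O)OC(=O)C[C@H]1[C@@H](C=O)C(=C)CCCC(C)=O | intermediate (not isolated)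
33 | diiodosamarium alkoxide of the ring-A lactol (both C2 anomers, interconverting) | C=C(CCCC(C)=O)[C@@H]1C(O[Sm](I)I)OC=C2[C@H](C/C=C(\C)COC(C)=O)OC(=O)C[C@H]21 | intermediate (not isolated)
34 | CNP0120157.1 | C=C(CCCC(C)=O)[C@@H]1[C@@H](OC(C)=O)OC=C2[C@H](C/C=C(\C)COC(C)=O)OC(=O)C[C@H]21 | target

**Totals and risks**

Total step count: 19 (17 on the main line; steps 6 and 10 prepare reagents 15 and 22).
Longest linear sequence: 17 steps (steps 1–5, 7–9 and 11–19, from 1).

Steps most likely to fail:

1. Step 19 (proposed new method). Electron transfer may go to the C2 formyl group instead (pinacol coupling or reduction). The C4 enolate may be protonated on carbon or expel the C6 carboxylate before it closes ring A. It may also form with its oxygen syn to C6, which cannot cyclise. The fallback separates reduction from ring closure with known reactions. Setting out from 31, the less hindered C2 formyl group is converted selectively into its dimethyl acetal (HC(OMe)3, MeOH, pyridinium p-toluenesulfonate, 0 °C; the C4 formyl group sits on a quaternary cyclopropane carbon) to give the cyclopropane lactone C2 dimethyl acetal F1. SmI2/t-BuOH in THF at −78 °C followed by Ac2O opens the cyclopropane and O-acetylates the samarium enolate, giving the ring-B lactone C4 enol acetate F2. Pyridinium p-toluenesulfonate in wet acetone then unmasks C2 while C4=C5 stays locked, giving the enol acetate aldehyde F3. Bu3SnOMe cleaves the enol acetate to the neutral tin enolate, whose oxygen closes onto the C2 formyl group, and Ac2O acetylates the stannyl lactol, returning to the route at 34.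

2. Step 15 (key step). Carbene insertion into the allylic C11–H bonds, hydride transfer from C6, or weak facial control because the branched C1 group must take the endo position could erode the cyclopropanation. The fallback makes the same two bonds by a polar, stepwise ammonium ylide route. From 25, bromoacetyl bromide/pyridine gives the C6 bromoacetate F4. HF·pyridine removes both silyl groups to give the bromoacetate diol F5. MnO2 oxidises only the allylic C4 alcohol to give the bromoacetate enal F6, in which C10 is a Michael acceptor. DABCO (catalytic) with Cs2CO3 in MeCN forms the ammonium ylide at C9, which adds to C10 and is then displaced by the C5 enolate (Michael-initiated ring closure), giving the cyclopropane lactone hydroxy aldehyde F7. The Tsuji–Wacker conditions of step 16 give the corresponding methyl ketone F8, and Dess–Martin oxidation of the C2 alcohol returns to the route at 31.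

3. Step 11. The hindered Z-enal may react sluggishly, isomerise on the Lewis acid, or be attacked on the wrong face. The fallback makes the C6–C11 bond and the side chain in separate, reagent-controlled operations. From 19, a Nagao acetate aldol reaction (N-acetyl-(4R)-4-isopropyl-1,3-thiazolidine-2-thione, Sn(OSO2CF3)2, N-ethylpiperidine, CH2Cl2, −78 °C; the auxiliary enantiomer expected to deliver the tin enolate to the Si face) gives the β-hydroxy acyl thiazolidinethione F9. i-Bu2AlH at −78 °C reduces the thioimide directly to the β-hydroxy aldehyde F10. Wittig reaction with methyl 2-(triphenylphosphoranylidene)propanoate then gives the E-enoate and returns to the route at 23.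

**Further compounds**

F1 | step 19 | cyclopropane lactone with C4 formyl group and C2 dimethyl acetal | O=C1O[C@@H](C/C=C(\C)COC(C)=O)[C@@]2(C=O)[C@@H]1[C@H]2[C@@H](C(OC)OC)C(=C)CCCC(C)=O
F2 | step 19 | ring-B δ-lactone with C4 (E)-enol acetate and C2 dimethyl acetal | CC(=O)O/C=C1/[C@H](C/C=C(\C)COC(C)=O)OC(=O)C[C@H]1[C@@H](C(OC)OC)C(=C)CCCC(C)=O
F3 | step 19 | ring-B δ-lactone with C4 (E)-enol acetate and free C2 aldehyde | CC(=O)O/C=C1/[C@H](C/C=C(\C)COC(C)=O)OC(=O)C[C@H]1[C@@H](C=O)C(=C)CCCC(C)=O
F4 | step 15 | C6 bromoacetate of 25 | BrCC(=O)O[C@@H](C/C=C(\C)COC(C)=O)/C(CO[Si](C(C)C)(C(C)C)C(C)C)=C\[C@@H](CO[Si](C(C)C)(C(C)C)C(C)C)C(=C)CCCC=C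
F5 | step 15 | C6 bromoacetate with free C4 and C2 hydroxymethyl groups | BrCC(=O)O[C@@H](C/C=C(\C)COC(C)=O)/C(CO)=C\[C@@H](CO)C(=C)CCCC=C
F6 | step 15 | C6 bromoacetate with C4 formyl group (enal) and C2 hydroxymethyl group | BrCC(=O)O[C@@H](C/C=C(\C)COC(C)=O)/C(C=O)=C\[C@@H](CO)C(=C)CCCC=C
F7 | step 15 | cyclopropane-fused γ-lactone with C4 formyl, C2 hydroxymethyl and terminal alkene | O=C1O[C@@H](C/C=C(\C)COC(C)=O)[C@@]2(C=O)[C@@H]1[C@H]2[C@@H](CO)C(=C)CCCC=C
F8 | step 15 | cyclopropane-fused γ-lactone with C4 formyl, C2 hydroxymethyl and methyl ketone | O=C1O[C@@H](C/C=C(\C)COC(C)=O)[C@@]2(C=O)[C@@H]1[C@H]2[C@@H](CO)C(=C)CCCC(C)=O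
F9 | step 11 | (4R)-4-isopropyl-3-[(3S)-3-hydroxyacyl]-1,3-thiazolidine-2-thione aldol adduct of 19 | S=C1SC[C@@H](C(C)C)N1C(=O)C[C@H](O)/C(CO[Si](C(C)C)(C(C)C)C(C)C)=C\[C@@H](CO[Si](C(C)C)(C(C)C)C(C)C)C(=C)CCCC=C
F10 | step 11 | (3S,4Z,6R)-3-hydroxy-7-methylidene-4,6-bis{[(triisopropylsilyl)oxy]methyl}dodeca-4,11-dienal | O=CC[C@H](O)/C(CO[Si](C(C)C)(C(C)C)C(C)C)=C\[C@@H](CO[Si](C(C)C)(C(C)C)C(C)C)C(=C)CCCC=C
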